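The data come from a simulation with made-up constants, noise included.

We decide to reckon this flask in charges of precatalyst and not in days, and to ask what one charge can do before its catalyst stops working.

all flasks: starting material 20 mM; temperature 25 °C
- alpha: reagent 60 mM; precatalyst 20 µM; the very flask that is asked about, followed so far
- beta: reagent 60 mM; precatalyst 40 µM; run made earlier
- flask: reagent 60.0 mM; precatalyst 20 µM; time 6.0 d

| run | time / d | target / % | starting material / % |
|---|---|---|---|
| alpha | 0.417 | 30.8 | 69.5 |
| alpha | 0.833 | 56.1 | 43.7 |
| alpha | 2.08 | 76.6 | 23.5 |
| alpha | 5.00 | 79.5 | 20.6 |
| beta | 1.04 | 94.2 | 5.7 |
| beta | 2.00 | 98.9 | 0.7 |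
| beta | 3.00 | 99.9 | 0.3 |
| beta | 4.00 | 98.8 | 0.4 |

(readings scatter by 0.3 percentage points)

- target, in percent of the starting material first charged, at 6.0 d
- the remedy with the largest gain of target, or "none" below 2 percentage points (grey / amber / red / green / violet / none)
- target present, with what was taken out counted in, in percent of the starting material first charged, after amber
- target present, with what was taken out counted in, in percent of the starting material first charged, after red

- grey: change nothing and wait 6.0 d more
- amber: at 6.0 d add precatalyst, 100% of the amount charged, then wait 6.0 d
- red: at 6.0 d add reagent, 50.0% of the amount charged, then wait 6.0 d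
- green: at 6.0 d take out 90% of the target then present, then wait 6.0 d
- violet: at 6.0 d raise the temperature by 10 K, then wait 6.0 d

- what is taken out of target is counted as made
- the earlier runs were read with a standard deviation of 0.3 percentage points
- additions bring no volume worth counting
- the earlier runs do not show what temperature does; that part of a forecast is a guess

Alpha made 30.8% in its first 0.417 d but 2.9 percentage points between 2.08 d and 5.00 d, far less, although starting material still stood at 23.5% at the start of that stretch. Beta, with twice the precatalyst, left 0.4%. So we read alpha's stall as a fading catalyst, freeze [reagent] at its charge, and take alpha's last reading, 79.5%, as the charge budget, the target one charge of precatalyst makes before the flask stalls. That leaves 20.5% for a second charge, and two extreme flasks bound what it does.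

Fixed amount per charge (saturated, rate independent of [starting material]): a second charge can make 79.5%, more than the 20.5% present, so target reaches 100%.

Fixed fraction per charge (first order in starting material): 20.5% of 20.5% stays, which is 4.20%, so target reaches 95.8%.

Beta is such a double charge given at once, and its 0.4% left is less than the fixed-fraction figure, so we place the real flask near the fixed-amount end. Amber will meet [reagent] lowered by about a quarter if one reagent goes per target, which can pull it below the fixed-amount figure. We therefore commit to about 79.5% now and to amber as the best remedy, close to the top of the range. Remedies that bring no catalyst have just the late trickle to work with, though what heat does is a guess.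

The forecast gave 79.9% (79% to 81%) now, amber as best, 99% (95% to 100%) after amber and 80.2% (79.2% to 82%) after red, on the ground “so the catalyst is dying”.

The flask gives 79.8% now and amber as best, with a gain of 20 points against 0.019 points for red, and 99.5% after amber and 79.8% after red.

    starting material + reagent + free catalyst → target + free catalyst, rate k1*[starting material]*[reagent]*[free catalyst]/(1 + ([starting material]/sat1)) (3.83 mM, k = 3.39 × 10⁵ L² mol⁻² h⁻¹, Ea = 38.0 kJ mol⁻¹)
    free catalyst → spent catalyst (k = 0.0600 h⁻¹, Ea = 104 kJ mol⁻¹)
    precatalyst → free catalyst (k = 0.259 h⁻¹, Ea = 96.0 kJ mol⁻¹)
    (constants at 25 °C)

Target formed while free catalyst stood in the flask: at 0.600 d free catalyst was 51.7% of the catalyst charged and target 43.9%, and at 3.00 d they were 1.73% and 78.9%. At 6.00 d free catalyst was 0.0230%, beside 20.2% of starting material and 73.4% of reagent. Amber's 99.5% lies above the fixed-fraction figure, near the fixed-amount end. Scaled by [reagent], the budget estimates a neighbour of this flask with 36 mM of reagent at 47.7% by the fixed-amount reckoning and 61.4% by the fixed-fraction one, and that neighbour gave 51.8% at 6.00 d.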